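**Assumption:** the target is planar and achiral (no stereocentre), so the "single enantiomer" is simply the compound itself and no stereocontrol is needed.

**Retrosynthetic overview**
1. Remove the C2–Br and C3–Br bonds: late double electrophilic bromination of the pyrrole ring of 5,6-dibromo-1H-indole.
2. 5,6-Dibromo-1H-indole comes from methyl 5,6-dibromo-1H-indole-3-carboxylate by ester hydrolysis and protodecarboxylation; the ester is a removable C3 blocking and deactivating group.
3. The dibromo ester comes from commercial methyl 1H-indole-3-carboxylate and Br2; with C3 blocked, bromination goes to C5 and C6.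
4. No ring is formed: the indole bicycle is bought intact and only substituted.

**Route**

Step 1
Reactants: 1 methyl 1H-indole-3-carboxylate; 2 bromine
Product: 5 methyl 5,6-dibromo-1H-indole-3-carboxylate, via methyl 6-bromo-1H-indole-3-carboxylate 3 (not isolated), via methyl 5-bromo-1H-indole-3-carboxylate 4 (not isolated)
Conditions: Br2 (2.2 equiv), AcOH, rt, 24–48 h; pour into water, filter, recrystallise
Reagents that add atoms: bromine, BrBr
Why: Electrophilic aromatic bromination in which the C3 ester blocks C3 and deactivates the pyrrole ring, so bromine enters the benzo ring at C6 and C5, the two monobromides 3 and 4 converge on 5, and the twice-brominated ring is too deactivated to react further (no stereocentre is formed).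

Step 2
Reactants: 5 methyl 5,6-dibromo-1H-indole-3-carboxylate
Product: 7 5,6-dibromo-1H-indole, via sodium 5,6-dibromo-1H-indole-3-carboxylate 6 (not isolated)
Conditions: NaOH (4 equiv), MeOH/H2O, microwave, 150 °C, sealed vial; dilute with water, extract with EtOAc
Reagents that add atoms: none
Why: Saponification followed by protodecarboxylation, in which hot aqueous base cleaves the ester to carboxylate 6 and ipso-protonation at the nucleophilic C3 then lets CO2 leave with rearomatisation, while the unactivated aryl bromides are inert to hydroxide in the absence of a metal catalyst.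

Step 3
Reactants: 7 5,6-dibromo-1H-indole; 8 N-bromosuccinimide
Product: 10 2,3,5,6-tetrabromo-1H-indole, via 3,5,6-tribromo-1H-indole 9 (not isolated)
Conditions: NBS (2.05 equiv), dry THF, −78 °C → rt, dark, Ar; rapid chromatography, store cold and dark
Reagents that add atoms: N-bromosuccinimide, O=C1CCC(=O)N1Br
Why: Electrophilic aromatic bromination of the pyrrole ring, in which the most nucleophilic position C3 reacts first to give 9 and the second equivalent brominates C2, the only pyrrole CH left, while the benzo ring is deactivated by its two bromines (the product is achiral, so no stereocentre has to be set).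

**Compound list**
1 | methyl 1H-indole-3-carboxylate | COC(=O)c1c[nH]c2ccccc12 | starting material
2 | bromine | BrBr | starting material
3 | methyl 6-bromo-1H-indole-3-carboxylate (not isolated) | COC(=O)c1c[nH]c2cc(Br)ccc12 | intermediate
4 | methyl 5-bromo-1H-indole-3-carboxylate (not isolated) | COC(=O)c1c[nH]c2ccc(Br)cc12 | intermediate
5 | methyl 5,6-dibromo-1H-indole-3-carboxylate | COC(=O)c1c[nH]c2cc(Br)c(Br)cc12 | intermediate
6 | sodium 5,6-dibromo-1H-indole-3-carboxylate (not isolated) | [Na+].[O-]C(=O)c1c[nH]c2cc(Br)c(Br)cc12 | intermediate
7 | 5,6-dibromo-1H-indole | Brc1cc2cc[nH]c2cc1Br | intermediate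
8 | N-bromosuccinimide | O=C1CCC(=O)N1Br | starting material
9 | 3,5,6-tribromo-1H-indole (not isolated) | Brc1c[nH]c2cc(Br)c(Br)cc12 | intermediate
10 | 2,3,5,6-tetrabromo-1H-indole | Brc1cc2[nH]c(Br)c(Br)c2cc1Br | target

**Total step count:** 3
**Longest linear sequence:** 3 steps

**Steps most likely to fail** (the route has only three steps; ranked from most to least risky)

Step 3 (double bromination of an N–H indole). The risks are over-oxidation to oxindole or isatin-type products by traces of water, and loss of the labile N–H 2,3-dibromoindole on work-up. The fallback sets out from 5,6-dibromo-1H-indole 7 and comes back to the route at the target 10. It introduces the C2 bromine by deoxybromination of a lactam instead of by electrophilic substitution. Compound 7 is chlorinated at C3 (N-chlorosuccinimide, DMF, rt) to give 5,6-dibromo-3-chloro-1H-indole F5. This is hydrolysed (85% H3PO4, 2-methoxyethanol, 100 °C) to 5,6-dibromoindolin-2-one F6. POBr3 in refluxing 1,2-dichloroethane converts the lactam into 2,5,6-tribromo-1H-indole F7. One equivalent of N-bromosuccinimide 8 (THF, −78 °C) then brominates the only free pyrrole position, C3, to give 10.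

Step 1 (regioselective dibromination). The risks are mixtures of mono- and tribromides or of regioisomeric dibromides that are hard to separate. The fallback sets out from bromine 2 (compound 1 is given up) and comes back to the route at 5,6-dibromo-1H-indole 7, so it replaces steps 1 and 2. It fixes the bromine pattern on a benzene precursor and then builds the pyrrole ring by a Leimgruber–Batcho indole synthesis. Commercial 4-bromo-2-methyl-1-nitrobenzene F1 is brominated with 2 (FeBr3 cat., 80 °C, dark) at the position para to methyl, meta to nitro and ortho to bromine, giving 1,2-dibromo-4-methyl-5-nitrobenzene F2. Condensation of the acidified methyl group with N,N-dimethylformamide dimethyl acetal (DMF, 110 °C) gives (E)-2-(4,5-dibromo-2-nitrophenyl)-N,N-dimethylethen-1-amine F3. Fe powder in AcOH/EtOH at 80 °C reduces the nitro group without touching the aryl bromides, and the aniline cyclises onto the enamine with loss of dimethylamine to give 7, which enters step 3.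

Step 2 (one-pot hydrolysis and decarboxylation). The risks are sluggish cleavage of the vinylogous carbamate ester, incomplete decarboxylation, or decomposition at 150 °C. The fallback sets out from methyl 5,6-dibromo-1H-indole-3-carboxylate 5 and comes back to the route at the target 10. It replaces protodecarboxylation by ipso-bromodecarboxylation, so the carboxyl group is exchanged directly for the C3 bromine. Ester 5 is saponified under conventional heating (aq. NaOH, MeOH, reflux; then HCl to pH 2) and 5,6-dibromo-1H-indole-3-carboxylic acid F4 is filtered off. Treatment of F4 with N-bromosuccinimide 8 (2.1 equiv, DMF, 0 °C → rt) brominates C3 at the ipso position with loss of CO2 to give 3,5,6-tribromo-1H-indole 9. The second equivalent brominates C2 in the same flask to give 10.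

**Further compounds**
F1 | step 1 | 4-bromo-2-methyl-1-nitrobenzene | Cc1cc(Br)ccc1[N+](=O)[O-]
F2 | step 1 | 1,2-dibromo-4-methyl-5-nitrobenzene | Cc1cc(Br)c(Br)cc1[N+](=O)[O-]
F3 | step 1 | (E)-2-(4,5-dibromo-2-nitrophenyl)-N,N-dimethylethen-1-amine | CN(C)/C=C/c1cc(Br)c(Br)cc1[N+](=O)[O-]
F4 | step 2 | 5,6-dibromo-1H-indole-3-carboxylic acid | OC(=O)c1c[nH]c2cc(Br)c(Br)cc12
F5 | step 3 | 5,6-dibromo-3-chloro-1H-indole | Clc1c[nH]c2cc(Br)c(Br)cc12
F6 | step 3 | 5,6-dibromoindolin-2-one | O=C1Cc2cc(Br)c(Br)cc2N1
F7 | step 3 | 2,5,6-tribromo-1H-indole | Brc1cc2cc(Br)c(Br)cc2[nH]1
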